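**Retrosynthetic overview**
- The methylene bridge is made last: a ring B C-methyl group is dehydrogenated to an exo-methylene trione, which is captured by C8 of the chromene (ring A).
- The (E)-geranyl chain is grown on ring B from an allyl group: cross-metathesis to a (Z)-alkenyl boronate, then stereoretentive sp2–sp3 Suzuki coupling.
- Key step: the quaternary stereocenter comes from a desymmetrising oxidative dearomatisation of symmetric 3,5-dimethylphloroacetophenone. A chiral aryloxy trivalent-iodine species (an enolonium equivalent) is attacked by allyltrimethylsilane at one of two homotopic C-methyl carbons.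
- Ring A: Friedel–Crafts butanoylation of phloroglucinol, then prenal condensation and oxa-6π electrocyclisation.
- Ring order: both carbocycles are bought as phloroglucinols; ring B is dearomatised, not built; the pyran ring (ring A branch) is the only ring formed.

Assumption: the sense of induction of the chiral iodane in step 2 cannot be predicted for a new reaction; the route is written for the reagent enantiomer that favours the (4R)-dienone.
Assumption: enolised triketone rings are drawn in the tautomer of the target SMILES, and CIP descriptors refer to the tautomer drawn.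

**Step 1**
Reactants: 1 1-(2,4,6-trihydroxyphenyl)ethan-1-one (phloroacetophenone)
Product: 2 1-(2,4,6-trihydroxy-3,5-dimethylphenyl)ethan-1-one
Conditions: MeI (2.2 equiv), NaOMe (3.2 equiv), MeOH, 0 °C to rt, 16 h; aq. HCl work-up
Reagents that add atoms: iodomethane, CI
Why: The phloroglucinol phenoxide is a strong carbon nucleophile and undergoes Friedel–Crafts-type C-alkylation at both free ring carbons, with stoichiometry limiting over-methylation (mono- and trimethyl by-products are removed by chromatography); no stereocenter is formed.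

**Step 2**
Reactants: 2 1-(2,4,6-trihydroxy-3,5-dimethylphenyl)ethan-1-one
Product: 4 (4R)-2-acetyl-3,5-dihydroxy-4,6-dimethyl-4-(prop-2-en-1-yl)cyclohexa-2,5-dien-1-one, via aryloxyiodane 3 (not isolated)
Conditions: C2-symmetric ArI(OAc)2 (1.0 equiv, preformed, of the handedness that delivers the (4R) product; Ar = 2,6-bis{[1-(mesitylamino)-1-oxopropan-2-yl]oxy}phenyl), CH2=CHCH2SiMe3 (3 equiv), CH2Cl2/(CF3)2CHOH 9:1, −40 °C, 2 h
Reagents that add atoms: allyltrimethylsilane, C=CC[Si](C)(C)C
Why: Proposed new method: the most acidic 4-OH of 2 exchanges onto trivalent iodine to give aryloxyiodane 3, in which the methyl-bearing ring carbons ortho to the bound oxygen are electrophilic (enolonium/phenoxenium equivalent), so the π-nucleophilic allylsilane bonds to one of them with loss of the aryl iodide and silyl elimination (SE2′), joining two innately nucleophilic carbons; the two faces of each methyl-bearing carbon are enantiotopic and the hydrogen-bonded lactamide arms of the chiral aryl iodide expose one of them, setting the quaternary stereocenter as (4R); the closest known reactions are the PhI(OAc)2-mediated oxidative allylation of phenols with allylsilanes (oxidative Hosomi–Sakurai dearomatisation) and the enantioselective oxidative dearomatisation of phenols by lactamide-based chiral aryl iodides with oxygen or tethered carbon nucleophiles.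

**Step 3**
Reactants: 4 (4R)-2-acetyl-3,5-dihydroxy-4,6-dimethyl-4-(prop-2-en-1-yl)cyclohexa-2,5-dien-1-one
Product: 5 (4R)-2-acetyl-3,5-dihydroxy-4,6-dimethyl-4-[(2Z)-3-(4,4,5,5-tetramethyl-1,3,2-dioxaborolan-2-yl)but-2-en-1-yl]cyclohexa-2,5-dien-1-one
Conditions: CH2=C(Me)B(pin) (3 equiv), second-generation Grubbs catalyst RuCl2(=CHPh)(PCy3)(H2IMes) (5 mol %), CH2Cl2, 40 °C, 12 h
Reagents that add atoms: 4,4,5,5-tetramethyl-2-(prop-1-en-2-yl)-1,3,2-dioxaborolane (isopropenylboronic acid pinacol ester), CC(=C)B1OC(C)(C)C(C)(C)O1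
Why: The chain is grown from allyl because allylsilanes bond through their γ-carbon (a geranylsilane would deliver its tertiary carbon), and olefin cross-metathesis of a terminal alkene with 2-propenyl pinacol boronate gives the trisubstituted alkenyl boronate with boron trans to the allylic CH2 (Z by CIP), leaving the quaternary stereocenter untouched.

**Step 4**
Reactants: 5 (4R)-2-acetyl-3,5-dihydroxy-4,6-dimethyl-4-[(2Z)-3-(4,4,5,5-tetramethyl-1,3,2-dioxaborolan-2-yl)but-2-en-1-yl]cyclohexa-2,5-dien-1-one
Product: 6 (4R)-2-acetyl-4-[(2E)-3,7-dimethylocta-2,6-dien-1-yl]-3,5-dihydroxy-4,6-dimethylcyclohexa-2,5-dien-1-one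
Conditions: Me2C=CHCH2CH2Br (1.5 equiv), Pd(OAc)2 (5 mol %), P(t-Bu)2Me·HBF4 (10 mol %), KOt-Bu (4.5 equiv), t-amyl alcohol, rt, 24 h; aq. citric acid work-up
Reagents that add atoms: 5-bromo-2-methylpent-2-ene, CC(C)=CCCBr
Why: Suzuki–Miyaura sp2–sp3 coupling of an alkenyl boronate with a primary alkyl bromide under a bulky electron-rich trialkylphosphine–palladium catalyst (fast oxidative addition, slow β-hydride elimination) proceeds with retention at the alkenyl carbon, so the (Z)-boronate gives the (E)-geranyl olefin while the triketone is carried as its inert potassium enolate.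

**Step 5**
Reactants: 7 benzene-1,3,5-triol (phloroglucinol)
Product: 8 1-(2,4,6-trihydroxyphenyl)butan-1-one
Conditions: n-PrCOCl (1.1 equiv), AlCl3 (3.5 equiv), PhNO2, rt to 60 °C; ice/aq. HCl
Reagents that add atoms: butanoyl chloride, CCCC(Cl)=O
Why: Friedel–Crafts C-acylation of the electron-rich triol stops at mono-acylation because the chelated aryl ketone is deactivated.

**Step 6**
Reactants: 8 1-(2,4,6-trihydroxyphenyl)butan-1-one
Product: 10 1-(5,7-dihydroxy-2,2-dimethyl-2H-chromen-6-yl)butan-1-one, via ortho-quinone methide 9 (not isolated)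
Conditions: Me2C=CHCHO (1.5 equiv), ethylenediammonium diacetate (20 mol %), toluene, 110 °C, 6 h
Reagents that add atoms: 3-methylbut-2-enal, CC(C)=CC=O
Why: Knoevenagel-type condensation of the aldehyde at a free ring carbon and dehydration give ortho-quinone methide 9, whose oxa-6π electrocyclisation through the oxygen para to the acyl group forms the 2,2-dimethyl-2H-chromene 10 (the 8-butanoyl regioisomer from closure through an ortho oxygen is separated by chromatography and can be re-equilibrated thermally).

**Step 7**
Reactants: 6 (4R)-2-acetyl-4-[(2E)-3,7-dimethylocta-2,6-dien-1-yl]-3,5-dihydroxy-4,6-dimethylcyclohexa-2,5-dien-1-one; 10 1-(5,7-dihydroxy-2,2-dimethyl-2H-chromen-6-yl)butan-1-one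
Product: 12 1-[8-({(3R)-5-acetyl-3-[(2E)-3,7-dimethylocta-2,6-dien-1-yl]-2,4-dihydroxy-3-methyl-6-oxocyclohexa-1,4-dien-1-yl}methyl)-5,7-dihydroxy-2,2-dimethyl-2H-chromen-6-yl]butan-1-one, via exo-methylene trione 11 (not isolated)
Conditions: Ag2O (1.2 equiv), TEMPO (20 mol %), THF, 0 °C, 30 min; then 10 (1.5 equiv), 0 °C to rt
Reagents that add atoms: none
Why: Ag2O/TEMPO dehydrogenation of the C-methyl group on the enolised triketone carbon gives exo-methylene trione 11 (an ortho-quinone-methide-type Michael acceptor), to which the only free aromatic carbon (C8) of 10 adds in a Friedel–Crafts-type Michael addition followed by re-enolisation, the quaternary stereocenter being untouched.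

**Compound list**
1 | 1-(2,4,6-trihydroxyphenyl)ethan-1-one (phloroacetophenone) | CC(=O)c1c(O)cc(O)cc1O | starting material
2 | 1-(2,4,6-trihydroxy-3,5-dimethylphenyl)ethan-1-one | CC(=O)c1c(O)c(C)c(O)c(C)c1O | intermediate
3 | acetoxy(aryl)(aryloxy)iodane: 2 bound through its 4-oxygen to the trivalent iodine of the C2-symmetric 2,6-bis{[1-(mesitylamino)-1-oxopropan-2-yl]oxy}phenyl iodide unit (one enantiomer, configuration not encoded in the SMILES), acetate as third ligand | CC(=O)c1c(O)c(C)c(OI(OC(C)=O)c2c(OC(C)C(=O)Nc3c(C)cc(C)cc3C)cccc2OC(C)C(=O)Nc2c(C)cc(C)cc2C)c(C)c1O | intermediate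
4 | (4R)-2-acetyl-3,5-dihydroxy-4,6-dimethyl-4-(prop-2-en-1-yl)cyclohexa-2,5-dien-1-one | CC1=C(O)[C@@](C)(CC=C)C(O)=C(C(C)=O)C1=O | intermediate
5 | (4R)-2-acetyl-3,5-dihydroxy-4,6-dimethyl-4-[(2Z)-3-(4,4,5,5-tetramethyl-1,3,2-dioxaborolan-2-yl)but-2-en-1-yl]cyclohexa-2,5-dien-1-one | CC1=C(O)[C@@](C)(C/C=C(\C)B2OC(C)(C)C(C)(C)O2)C(O)=C(C(C)=O)C1=O | intermediate
6 | (4R)-2-acetyl-4-[(2E)-3,7-dimethylocta-2,6-dien-1-yl]-3,5-dihydroxy-4,6-dimethylcyclohexa-2,5-dien-1-one | CC1=C(O)[C@@](C)(C/C=C(\C)CCC=C(C)C)C(O)=C(C(C)=O)C1=O | intermediate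
7 | benzene-1,3,5-triol (phloroglucinol) | Oc1cc(O)cc(O)c1 | starting material
8 | 1-(2,4,6-trihydroxyphenyl)butan-1-one | CCCC(=O)c1c(O)cc(O)cc1O | intermediate
9 | 4-butanoyl-3,5-dihydroxy-6-(3-methylbut-2-en-1-ylidene)cyclohexa-2,4-dien-1-one (ortho-quinone methide) | CCCC(=O)C1=C(O)C(=CC=C(C)C)C(=O)C=C1O | intermediate
10 | 1-(5,7-dihydroxy-2,2-dimethyl-2H-chromen-6-yl)butan-1-one | CCCC(=O)c1c(O)cc2OC(C)(C)C=Cc2c1O | intermediate
11 | (4S)-2-acetyl-4-[(2E)-3,7-dimethylocta-2,6-dien-1-yl]-3-hydroxy-4-methyl-6-methylidenecyclohex-2-ene-1,5-dione (same spatial arrangement as 6; the descriptor changes with the tautomer) | C=C1C(=O)[C@@](C)(C/C=C(\C)CCC=C(C)C)C(O)=C(C(C)=O)C1=O | intermediate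
12 | 1-[8-({(3R)-5-acetyl-3-[(2E)-3,7-dimethylocta-2,6-dien-1-yl]-2,4-dihydroxy-3-methyl-6-oxocyclohexa-1,4-dien-1-yl}methyl)-5,7-dihydroxy-2,2-dimethyl-2H-chromen-6-yl]butan-1-one | CCCC(=O)c1c(O)c2c(c(CC3=C(O)[C@@](C)(C/C=C(\C)CCC=C(C)C)C(O)=C(C(C)=O)C3=O)c1O)OC(C)(C)C=C2 | target

**Step count**
Total: 7 steps. Longest linear sequence: 5 steps (steps 1, 2, 3, 4 and 7); the ring A branch (steps 5 and 6) joins in step 7.

**Steps most likely to fail**

Step 2 is the riskiest. Enantioselection with an external carbon nucleophile on a chiral aryloxy trivalent-iodine species is unproven. The β-silyl cation may also be trapped by a neighbouring oxygen (formal [3+2] adduct), and a second oxidation of 4 must be avoided by using no more than one equivalent of oxidant at low temperature. Compound 4 should be kept below about 60 °C, because a degenerate Cope shift of the allyl group to the neighbouring C-methyl carbon would racemise it. The fallback sets out from 2 and returns to the route at 4. Oxidative allylation of 2 with achiral PhI(OAc)2 and allyltrimethylsilane in (CF3)2CHOH, the racemic form of the same coupling, gives racemic 2-acetyl-3,5-dihydroxy-4,6-dimethyl-4-(prop-2-en-1-yl)cyclohexa-2,5-dien-1-one F1. The acidic triketone is then resolved by crystallisation with N,N-dimethyl-1-phenylethylamine, using the enantiomer that gives the less soluble salt with the (4R)-enolate: the N,N-dimethyl-1-phenylethylammonium (4R)-enolate salt F2 is separated from the N,N-dimethyl-1-phenylethylammonium (4S)-enolate salt F3. Acidification of F2 with dilute HCl gives 4.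

Step 4 is the second risk. The alkyl bromide coupling has to run on a polyanionic triketonate that can bind palladium, and a hindered trisubstituted alkenyl pinacol boronate may transmetalate slowly. The fallback sets out from 5 and returns at 6 with the coupling roles reversed. Iododeboronation with retention (NaOH, I2, THF/H2O, 0 °C, thiosulfate work-up) gives (4R)-2-acetyl-3,5-dihydroxy-4-[(2E)-3-iodobut-2-en-1-yl]-4,6-dimethylcyclohexa-2,5-dien-1-one F4. After conversion to its sodium enolate with NaH, F4 undergoes Negishi coupling with Me2C=CHCH2CH2ZnBr (from the bromide, Zn dust and LiCl) and Pd(PPh3)4 in THF at 40 °C to give 6 with retention of the olefin geometry.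

Step 7 is the third risk. The electron-rich phloroglucinol 10 may itself be oxidised by Ag2O/TEMPO, and the exo-methylene trione 11 can dimerise by hetero-Diels–Alder reaction before it is trapped. The fallback sets out from 6 and returns at 12 by separating oxidation from coupling. The same Ag2O/TEMPO oxidation run in the presence of morpholine (3 equiv) gives the aza-Michael adduct (4R)-2-acetyl-4-[(2E)-3,7-dimethylocta-2,6-dien-1-yl]-3,5-dihydroxy-4-methyl-6-(morpholin-4-ylmethyl)cyclohexa-2,5-dien-1-one F5, a storable Mannich base. Warming F5 with 10 in dioxane at 60 °C releases morpholine and regenerates 11 slowly with no oxidant present, so that 10 adds to it as in step 7.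

**Further compounds**
F1 | step 2 | racemic 2-acetyl-3,5-dihydroxy-4,6-dimethyl-4-(prop-2-en-1-yl)cyclohexa-2,5-dien-1-one | CC1=C(O)C(C)(CC=C)C(O)=C(C(C)=O)C1=O
F2 | step 2 | N,N-dimethyl-1-phenylethylammonium salt of the enolate of (4R)-2-acetyl-3,5-dihydroxy-4,6-dimethyl-4-(prop-2-en-1-yl)cyclohexa-2,5-dien-1-one (configuration of the amine, the same in F2 and F3, not encoded in either SMILES) | CC1=C([O-])[C@@](C)(CC=C)C(O)=C(C(C)=O)C1=O.CC([NH+](C)C)c1ccccc1
F3 | step 2 | N,N-dimethyl-1-phenylethylammonium salt of the enolate of (4S)-2-acetyl-3,5-dihydroxy-4,6-dimethyl-4-(prop-2-en-1-yl)cyclohexa-2,5-dien-1-one | CC1=C([O-])[C@](C)(CC=C)C(O)=C(C(C)=O)C1=O.CC([NH+](C)C)c1ccccc1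
F4 | step 4 | (4R)-2-acetyl-3,5-dihydroxy-4-[(2E)-3-iodobut-2-en-1-yl]-4,6-dimethylcyclohexa-2,5-dien-1-one | CC1=C(O)[C@@](C)(C/C=C(\C)I)C(O)=C(C(C)=O)C1=O
F5 | step 7 | (4R)-2-acetyl-4-[(2E)-3,7-dimethylocta-2,6-dien-1-yl]-3,5-dihydroxy-4-methyl-6-(morpholin-4-ylmethyl)cyclohexa-2,5-dien-1-one | C1COCCN1CC1=C(O)[C@@](C)(C/C=C(\C)CCC=C(C)C)C(O)=C(C(C)=O)C1=O
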